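**Questions asked.** There are 5 questions: which flask holds most product, and how much each of the 4 flasks holds at the end.

| setting | north | north-west | west | Thursday's | Wednesday's | Sunday's | Saturday's |
|---|---|---|---|---|---|---|---|
| substrate | 0.060 M | 0.060 M | 0.060 M | 0.060 M | 0.060 M | 0.060 M | 0.060 M |
| partner | 0.70 equiv | 0.35 equiv | 1.4 equiv | 0.700 equiv | 0.700 equiv | 0.700 equiv | 0.700 equiv |
| reagent | 2 equiv | 2 equiv | 2 equiv | 2.00 equiv (fed, over 3.0 d) | 2.00 equiv (fed, over 3.0 d) | 2.00 equiv | 2.00 equiv (in portions, 2, over 3.0 d) |
| temperature | 10 °C | 25 °C | 10 °C | 25 °C |  | 25 °C | 25 °C |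
| remark | run made earlier | run made earlier | run made earlier | all else is in the flask from the start; the feed brings no volume worth counting | the addition at −5 °C, then warmed to 25 °C; the feed brings no volume worth counting | everything together at the start | first portion at the start, last at 3.0 d |
| time |  |  |  | 4.0 d | 4.0 d | 4.0 d | 4.0 d |

| run | time / d | product / % | substrate / % |
|---|---|---|---|
| north | 1.25 | 1.7 | 51.4 |
| north | 2.50 | 5.1 | 33.5 |
| north | 4.00 | 11.3 | 22.8 |
| north | 5.00 | 13.6 | 18.1 |
| north-west | 0.833 | 7.0 | 12.8 |
| north-west | 1.67 | 15.4 | 2.9 |
| north-west | 2.50 | 19.9 | 1.7 |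
| north-west | 3.00 | 22.7 | 0.7 |
| west | 1.67 | 3.8 | 58.6 |
| west | 4.00 | 13.3 | 46.8 |
| west | 5.00 | 17.7 | 44.5 |
| west | 6.00 | 20.4 | 43.1 |

(standard deviation of a reading: 0.5 percentage points)

* the flask with the highest amount of product, in percent of the substrate charged ("all alike" if they lie within 1.5 percentage points) (Thursday's / Wednesday's / Sunday's / Saturday's / all alike)
* final product, as a percentage of the substrate charged, in Thursday's
* final product, as a percentage of the substrate charged, in Wednesday's
* final product, as a percentage of the substrate charged, in Sunday's
* final product, as a percentage of the substrate charged, in Saturday's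

- what was read earlier has a scatter of 0.5 percentage points, one standard deviation

**What matters.** The temperature has to be known well, since Wednesday's spends 3.0 d at −5 °C and then has 1.00 d at 25 °C. The partner has to be known well too: I assume each product takes one partner, so an error in the partner charge moves the yield limit point for point. What stays after the partner, 1.30 equiv, exceeds the partner charge, so a small error in the reagent leaves that limit where it is.

**Product ceiling.** If each partner and each substrate takes one reagent, 1.4 equiv of partner in the west run leaves 0.600 equiv of reagent for the substrate. Its substrate reading still falls slowly and stands at 43.1 % at 6.00 d, near the 40.0 % that this balance would strand. So I read the west run as the partner taking its share of reagent away from the substrate. For these charges I call the smaller of the partner charge and the reagent left after the partner the product ceiling, 70.0 %, with the partner as limiting reagent.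

**My estimate.** The north-west run, at 25 °C, has a ceiling equal to its partner charge of 0.35 equiv, and by 3.00 d the reading fills 64.9 % of it. The 4 flasks carry the same charges, so the ceiling does not rank them. Sunday's takes its reagent at the start, the other flasks spread it over 3.0 d, and I put Sunday's first. That share of Sunday's ceiling gives 45.4 %, a rough figure, as the north-west share was read at 3.00 d, not 4.0 d, and with half the partner.

**Forecast, result.** The forecast names Sunday's, with 40 % for Thursday's, 17 % for Wednesday's, 45 % for Sunday's and 38 % for Saturday's, holding that “early intermediate wins”. Sunday's gives 47.0 %, more than Thursday's 32.5 %, Saturday's 29.0 % and Wednesday's 16.1 %.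

    substrate + reagent → open intermediate (k = 4.40 × 10⁻⁴ M⁻¹ s⁻¹, Ea = 75.0 kJ mol⁻¹)
    reagent + partner → second intermediate (k = 0.00130 M⁻¹ s⁻¹, Ea = 58.0 kJ mol⁻¹)
    open intermediate + second intermediate → product (k = 9.30 × 10⁻⁵ M⁻¹ s⁻¹, Ea = 83.0 kJ mol⁻¹)
    (constants at 25 °C)

**Ceiling tested.** Sunday's reaches 69.9 % after 40.0 d, level with its ceiling of 70.0 %, and its reagent then stands at 15.0 % of its own charge, the 15.0 % the balance leaves. A neighbour of Sunday's with 1.20 equiv of partner has 0.800 equiv of reagent after the partner, less than its partner. Its ceiling is therefore 80.0 %, and 20.0 % of substrate should stay behind. At 4.00 d that neighbour holds 21.0 % of substrate, 1.09 % of its reagent charge and 57.1 % of product.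

The earlier runs and the new flask are simulated on assumed constants, and the scatter is random.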